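(The readings were computed for substances that don't exist; scatter was added.)

The meeting on the amber flask opened with the leftover: starting material stood at 0.6% by the first amber reading at 0.200 min, against a scatter of 0.5 percentage points, so talk turned to target and isomer of the product A.

all flasks: starting material 0.50 M
- amber: free catalyst 4.9 mol%; the very flask that is asked about, followed so far
- teal: free catalyst 9.8 mol%; run made earlier
- flask: free catalyst 4.9 mol%; time 6.0 min

| run | time / min | isomer of the product A / % | target / % | starting material / % |
|---|---|---|---|---|
| amber | 0.200 | 4.5 | 0.1 | 0.6 |
| amber | 0.667 | 10.1 | 1.8 | 0.3 |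
| amber | 1.00 | 11.1 | 0 | 0 |
| amber | 1.50 | 12.1 | 0.6 | 0.4 |
| amber | 2.50 | 12.7 | 0.9 | 0 |
| amber | 3.00 | 11.8 | 0 | 0.5 |
| teal | 0.417 | 13.8 | 0.7 | 0.2 |
| teal | 0.833 | 16.0 | 0.7 | 0 |
| teal | 1.33 | 17.7 | 1.7 | 1.2 |
| teal | 1.50 | 18.0 | 0.6 | 0.4 |
| teal | 2.00 | 17.8 | 2.2 | 0 |
| teal | 2.50 | 17.3 | 1.7 | 0.6 |

(readings scatter by 0.5 percentage points)

- percentages count the starting material that a species holds: one idle adduct counts as two
- target is meant together with its idle adduct
- reactions considered so far: starting material + free catalyst <-> target + free catalyst; target + free catalyst <-> isomer of the product A + free catalyst; isomer of the product A + free catalyst <-> isomer of the product B + free catalyst; isomer of the product B <-> starting material; free catalyst -> spent catalyst; starting material -> uncatalysed product; starting material + target <-> idle adduct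
- in an amount of target, one idle adduct counts as one target

1. share of isomer of the product A in isomer of the product A plus target at 1.5 s
2. share of isomer of the product A in isomer of the product A plus target at 6.0 min

I proposed treating target and isomer of the product A as a pre-equilibrium, and carrying one number, the balance share, c(isomer of the product A)/(c(isomer of the product A) + c(target)), taken as a reading from the summed readings of the amber and teal runs, in which single target readings run from 0% to 2.2% against a scatter of 0.5 points: 93.7%. I committed to that share at both asked times, granting that the first reading comes 8.00 times later than 1.5 s, so the early figure is an extrapolation.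

The forecast's author gave 93% for the late time, close to mine, but 60% for the early one, 34 points below mine, adding: “The share is poorly constrained, and is only a guess near 60%.”

    starting material + free catalyst ⇌ target + free catalyst, rate k1*[starting material]*[free catalyst] forward; the back reaction follows from the equilibrium constant (K = 20.0, k = 11.8 M⁻¹ s⁻¹)
    target + free catalyst ⇌ isomer of the product A + free catalyst, rate k2*[free catalyst]*[target] forward; the back reaction follows from the equilibrium constant (K = 14.5, k = 102 M⁻¹ s⁻¹)
    isomer of the product A + free catalyst ⇌ isomer of the product B + free catalyst, rate k3*[free catalyst]*[isomer of the product A] forward; the back reaction follows from the equilibrium constant (K = 3.00, k = 0.853 M⁻¹ s⁻¹)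
    isomer of the product B ⇌ starting material (k = 0.215 s⁻¹)
    free catalyst → spent catalyst (k = 0.0422 s⁻¹)
    starting material → uncatalysed product (k = 0.00111 s⁻¹)
    starting material + target ⇌ idle adduct, settled at all times (K = 2.78 M⁻¹)

The amber flask gives 93.7% at 1.5 s and 93.6% at 6.0 min, which puts the forecast's early figure 34 points low. With the falling back of starting material to isomer of the product B struck out, the early share is 54.1%. Put to use once more, the balance share turns the 9.96% of isomer of the product A at 0.600 min into 0.670% of target, and the flask holds 0.684%.

In the neighbour flask, charged with 2.0 M of starting material, the balance share gives 93.7%, and its 22.8% of isomer of the product A at 6.00 min implies 1.53% of target. The computed neighbour flask shows a share of 93.5% and 1.58% of target at that time.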